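The target is traced back to a coumarin. Numbering the pyrrole from nitrogen so that C2 carries the aryl group, the phenol oxygen, the benzene ring, C2, C3 and a carboxyl carbon parked on C3 form the pyranone ring of a chromen-2-one. The key step exploits this ortho-hydroxyaryl/C2–C3 relationship. In one operation glycine ethyl ester is fused onto 4-chloro-3-formylcoumarin, a β-chlorovinyl aldehyde embedded in the lactone. Nitrogen displaces chloride (N1–C2), and the glycine methylene condenses with the formyl carbon (C4–C5), closing the pyrrole. The two carboxyl groups land on C3 and C5 and are later exchanged ipso for bromine.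

Key step: step 2

Assumption: the target has no stereocentre, and its aryl–pyrrole axis (flanked only by OH/H and NH/Br) should rotate freely at room temperature, so it is one achiral compound and no enantiocontrol is needed.

Step 1
Reactants: 1 4-hydroxycoumarin
Product: 3 4-chloro-2-oxo-2H-chromene-3-carbaldehyde, via iminium chloride 2 (not isolated)
Conditions: POCl3 (3 equiv), DMF, 0 °C → 60 °C; ice water, filtration
Reagents that add atoms: N,N-dimethylformamide CN(C)C=O; phosphoryl chloride O=P(Cl)(Cl)Cl; water O
Why: Vilsmeier–Haack–Arnold chloroformylation, in which the enolic C3 attacks the chloroiminium ion, excess reagent exchanges the vinylogous acid OH at C4 for chloride, and cold water hydrolyses iminium 2 to the aldehyde without touching the lactone.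

Step 2
Reactants: 3 4-chloro-2-oxo-2H-chromene-3-carbaldehyde; 4 glycine ethyl ester hydrochloride
Product: 8 ethyl 4-oxo-1,4-dihydrochromeno[4,3-b]pyrrole-2-carboxylate, via glycine ethyl ester 5 (not isolated), via enaminoaldehyde 6 (not isolated), via aldol adduct 7 (not isolated)
Conditions: 4 (1.05 equiv), Et3N (3 equiv), EtOH, 0 °C → reflux
Reagents that add atoms: none
Why: The liberated amine 5 adds through nitrogen to C4 of 3, the β-carbon of both the lactone and the formyl carbonyl, and chloride leaves (addition–elimination at a vinylogous acid chloride), giving push–pull enaminoaldehyde 6 and the N1–C2 bond. Triethylamine then enolises the N–CH2–CO2Et unit, whose carbon attacks the adjacent formyl carbon in a 5-(enolexo)-exo-trig aldol closure (C4–C5 bond) to 7, and E1cB loss of water with tautomerisation makes the new ring aromatic. The closest known reaction type is the Fiesselmann-type annulation of β-chlorovinyl aldehydes with glycinates or thioglycolates, which is established for 4-chloro-3-formylcoumarins and α-amino esters. The two stereocentres of 7 are transient and are erased on aromatisation, so no stereocontrol is needed. The selectivity required is nitrogen attack at C4–Cl rather than at the formyl or lactone carbonyl: addition to CHO is reversible while chloride loss is not, the lactone carbonyl is the least electrophilic of the three sites, and about one equivalent of amine added cold leaves none for a second condensation. Once nitrogen sits on C4, the formyl carbon is the only electrophile the methylene carbon can reach through an unstrained ring.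

Step 3
Reactants: 8 ethyl 4-oxo-1,4-dihydrochromeno[4,3-b]pyrrole-2-carboxylate
Product: 9 trisodium 5-(2-oxidophenyl)-1H-pyrrole-2,4-dicarboxylate (carboxylates on C3 and C5 in the target numbering)
Conditions: NaOH (3.3 equiv), EtOH–H2O 1:1, reflux, N2; evaporated to dryness without acidification
Reagents that add atoms: sodium hydroxide [Na+].[OH-]
Why: Saponification (BAc2) of the ethyl ester and the aryl lactone is driven to the ring-opened side by formation of two carboxylates and a phenoxide; the salt is kept basic because protonating the C3 carboxylate would let the ortho phenol re-close the six-membered lactone, and ethanol is stripped because it would compete for the brominating agent in the next step.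

Step 4
Reactants: 9 trisodium 5-(2-oxidophenyl)-1H-pyrrole-2,4-dicarboxylate
Product: 11 pentabromopseudilin [2,4-dibromo-6-(3,4,5-tribromo-1H-pyrrol-2-yl)phenol], via sodium phenoxide 10 (not isolated)
Conditions: NBS (5.1 equiv, portionwise), DMF–H2O 9:1, 0 °C → rt, dark; aq Na2SO3; 1 M HCl to pH 3, EtOAc
Reagents that add atoms: N-bromosuccinimide O=C1CCC(=O)N1Br
Why: Electrophilic bromination is combined with ipso-bromodecarboxylation (the Hunsdiecker-type halodecarboxylation known for pyrrole carboxylates, electron-rich cinnamates and hydroxybenzoates): the phenoxide directs Br+ to C3' and C5', C4–H is the only free pyrrole position, attack at the carboxylate-bearing C5 (α to nitrogen) and C3 (enamine β-carbon and vinylogous ortho position of the phenoxide) gives σ-complexes that lose CO2 irreversibly, and because NBS releases only succinimide or its anion no strong acid arises, so the C3 carboxylate stays ionised and the lactone cannot re-form.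

Compound list
1 | 4-hydroxycoumarin | O=c1cc(O)c2ccccc2o1 | starting material
2 | N-[(4-chloro-2-oxo-2H-chromen-3-yl)methylidene]-N-methylmethanaminium chloride | C[N+](C)=Cc1c(Cl)c2ccccc2oc1=O.[Cl-] | intermediate (not isolated)
3 | 4-chloro-2-oxo-2H-chromene-3-carbaldehyde | O=Cc1c(Cl)c2ccccc2oc1=O | intermediate
4 | glycine ethyl ester hydrochloride | Cl.NCC(=O)OCC | starting material
5 | glycine ethyl ester | NCC(=O)OCC | intermediate (not isolated)
6 | ethyl N-(3-formyl-2-oxo-2H-chromen-4-yl)glycinate | CCOC(=O)CNc1c(C=O)c(=O)oc2ccccc12 | intermediate (not isolated)
7 | ethyl 3-hydroxy-4-oxo-1,2,3,4-tetrahydrochromeno[4,3-b]pyrrole-2-carboxylate (racemic, mixture of diastereomers) | CCOC(=O)C1NC2=C(C1O)C(=O)Oc1ccccc12 | intermediate (not isolated)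
8 | ethyl 4-oxo-1,4-dihydrochromeno[4,3-b]pyrrole-2-carboxylate | CCOC(=O)c1cc2c([nH]1)c1ccccc1oc2=O | intermediate
9 | trisodium 5-(2-oxidophenyl)-1H-pyrrole-2,4-dicarboxylate | [Na+].[Na+].[Na+].[O-]C(=O)c1cc(C([O-])=O)c([nH]1)-c1ccccc1[O-] | intermediate
10 | sodium 2,4-dibromo-6-(3,4,5-tribromo-1H-pyrrol-2-yl)phenoxide | [Na+].[O-]c1c(Br)cc(Br)cc1-c1[nH]c(Br)c(Br)c1Br | intermediate (not isolated)
11 | pentabromopseudilin, 2,4-dibromo-6-(3,4,5-tribromo-1H-pyrrol-2-yl)phenol (achiral) | Oc1c(Br)cc(Br)cc1-c1[nH]c(Br)c(Br)c1Br | target

Total step count: 4. Longest linear sequence: 4 steps, from 4-hydroxycoumarin.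

Steps most likely to fail

Step 4. Ipso substitution at the β-carboxylate may lag behind the other four brominations, so that unreacted material re-closes to the lactone on acidification. Surplus Br+ may also degrade the polybrominated pyrrole oxidatively in the presence of water. Fallback: setting out from 9, the salt is heated with NaOH in ethylene glycol at about 190 °C under nitrogen. This is an alkaline protodecarboxylation of the kind used on Knorr-type pyrrole diesters, and after neutralisation on work-up it should give 2-(1H-pyrrol-2-yl)phenol F1. Five equivalents of pyridinium tribromide in ethanol at 0 °C then brominate the five activated C–H positions (pyrrole C3, C4, C5 and the positions ortho and para to OH) by plain electrophilic substitution. The route is rejoined at 11.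

Step 3. Cleavage of the ester may be slow because the pyrrole N–H is deprotonated and deactivates the carbonyl. The lactone may partly re-close as the solution takes up CO2 or is concentrated. The uncertain assay of a crude hygroscopic salt would also upset the dosing of NBS. Fallback: setting out from 8, the saponification mixture is deliberately acidified so that the lactone re-closes. 4-oxo-1,4-dihydrochromeno[4,3-b]pyrrole-2-carboxylic acid F2 then precipitates and can be recrystallised and weighed. The pure acid is dissolved in exactly three equivalents of standardised aqueous NaOH at 60–80 °C and freeze-dried, which comes back to the route at 9.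

Step 2. The sequence may stall after the substitution, because the N–H···O=CH hydrogen bond holds the methylene away from the formyl group. A second glycinate may also condense at the aldehyde. Fallback: setting out from 3, diethyl aminomalonate hydrochloride and Et3N in EtOH at 0 °C should give diethyl 2-[(3-formyl-2-oxo-2H-chromen-4-yl)amino]propanedioate F3. Its far more acidic malonate C–H closes onto the formyl carbon in refluxing acetic acid (Kleinspehn–Paine pyrrole synthesis). The surplus ester is shed by hydrolysis and decarboxylation during aromatisation, and the route is rejoined at 8.

Further compounds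
F1 | step 4 | 2-(1H-pyrrol-2-yl)phenol | Oc1ccccc1-c1ccc[nH]1
F2 | step 3 | 4-oxo-1,4-dihydrochromeno[4,3-b]pyrrole-2-carboxylic acid | OC(=O)c1cc2c([nH]1)c1ccccc1oc2=O
F3 | step 2 | diethyl 2-[(3-formyl-2-oxo-2H-chromen-4-yl)amino]propanedioate | CCOC(=O)C(Nc1c(C=O)c(=O)oc2ccccc12)C(=O)OCC
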